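**Plan**

1. The oxolane is numbered O1, C2 (aryl), C3 (arm C9H2O–angeloyl), C4 (arm C7'H2–aryl), C5. The retrosynthesis cuts, in order, the ester bond C9O–C(=O), the two C–H bonds added across C4=C7', the ring bond C2–C3, then C3–C4, O1–C2H2 and aryl–C7'.
2. Enabling feature: C2 is a benzylic CH on the ring oxygen O1 and lies 1,5 to C3 along C3–C4–C5–O1–C2. A rhodium carbenoid at C3 of a 3,4-dimethoxybenzyl (veratryl) ether can therefore insert into a C2–H bond and close the only ring.
3. Forward: aryl alkyne → (E)-2-iodoallyl alcohol → veratryl ether → Pd coupling with ethyl diazoacetate (C3–C4) → C–H insertion (C2–C3, ring) → ester reduction → alkene hydrogenation → angeloylation.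
4. The C7' aryl group is placed anti to the diazo carbon (Z alkene). If it were syn, the carbenoid could close onto that electron-rich ring to give an indene. The alkene geometry vanishes on hydrogenation.
5. Stereochemistry: C2 comes from the chiral dirhodium carboxylate (choice between the enantiotopic benzylic hydrogens), C3 from base equilibration to 2,3-trans, C4 from hydrogenation anti to the C3 arm (3,4-cis). The Z geometry of the angelate is bought and preserved.

Key step: step 5

Assumption: the sense of induction of Rh2(R-PTTL)4 at C2 is taken by analogy with related dihydrobenzofuran closures; should the 2R series result, the mirror-image catalyst Rh2(S-PTTL)4 is used under the same conditions.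

**Route**

Step 1
Reactants: 1 4-iodo-1,2-dimethoxybenzene; 2 prop-2-yn-1-ol
Product: 3 3-(3,4-dimethoxyphenyl)prop-2-yn-1-ol
Conditions: PdCl2(PPh3)2 (2 mol%), CuI (4 mol%), Et3N, THF, rt
Reagents that add atoms: none
Why: Sonogashira coupling of an electron-rich aryl iodide with a terminal alkyne is routine and tolerates the free propargylic alcohol.

Step 2
Reactants: 3 3-(3,4-dimethoxyphenyl)prop-2-yn-1-ol
Product: 5 (2E)-3-(3,4-dimethoxyphenyl)-2-iodoprop-2-en-1-ol, via vinylstannane 4 (not isolated)
Conditions: Bu3SnH (1.2 equiv), PdCl2(PPh3)2 (2 mol%), THF, 0 °C to rt; then I2, CH2Cl2, 0 °C; aq. Na2S2O3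
Reagents that add atoms: iodine, II; tributyltin hydride, CCCC[SnH](CCCC)CCCC (its tin is present only in 4)
Why: Palladium-catalysed hydrostannation adds H and Sn syn with tin on the alkyne carbon next to the carbinol (hydride goes to the aryl-bearing carbon, as favoured by both the propargylic oxygen and the electron-rich ring), and iododestannylation proceeds with retention, so iodine should end up trans to the aryl group, any regioisomeric iodide being removed by chromatography.

Step 3
Reactants: 5 (2E)-3-(3,4-dimethoxyphenyl)-2-iodoprop-2-en-1-ol; 6 3,4-dimethoxybenzyl bromide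
Product: 7 4-[(1E)-3-[(3,4-dimethoxybenzyl)oxy]-2-iodoprop-1-en-1-yl]-1,2-dimethoxybenzene
Conditions: NaH, Bu4NI (cat.), THF, 0 °C to rt
Reagents that add atoms: none
Why: Williamson etherification of a primary allylic alkoxide with a reactive benzylic bromide should be clean, because the vinylic hydrogen is cis to iodine and anti-elimination to the alkyne is not available.

Step 4
Reactants: 7 4-[(1E)-3-[(3,4-dimethoxybenzyl)oxy]-2-iodoprop-1-en-1-yl]-1,2-dimethoxybenzene; 8 ethyl diazoacetate
Product: 9 ethyl (3Z)-2-diazo-3-{[(3,4-dimethoxybenzyl)oxy]methyl}-4-(3,4-dimethoxyphenyl)but-3-enoate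
Conditions: Pd(PPh3)4 (5 mol%), Et3N, Bu4NBr, MeCN, rt; product kept cold and used promptly
Reagents that add atoms: none
Why: Palladium-catalysed C–H cross-coupling of a vinyl iodide with an acceptor diazo compound (oxidative addition, amine-assisted palladation of the diazo carbon, reductive elimination) retains both the diazo group and the alkene geometry, so the aryl group stays anti to the diazo carbon.

Step 5
Reactants: 9 ethyl (3Z)-2-diazo-3-{[(3,4-dimethoxybenzyl)oxy]methyl}-4-(3,4-dimethoxyphenyl)but-3-enoate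
Product: 11 ethyl (2S,3S,4Z)-2-(3,4-dimethoxyphenyl)-4-(3,4-dimethoxybenzylidene)oxolane-3-carboxylate, via cis ester 10 (not isolated)
Conditions: Rh2(R-PTTL)4 [dirhodium tetrakis(N-phthaloyl-(R)-tert-leucinate)] (1 mol%), toluene, −60 °C, slow addition of 9; then DBU (0.1 equiv), 0 °C
Reagents that add atoms: none
Why: Rhodium-promoted loss of N2 gives a donor/acceptor (alkenyl, ester) carbenoid at C3 with no hydrogen on C4, and this inserts into one benzylic C2–H of the veratryl ether in a concerted but asynchronous step in which hydride shift to carbon runs ahead of C2–C3 bond formation. The closest known reaction type is the enantioselective dirhodium(II) carboxylate-catalysed 1,5-C–H insertion of aryl diazoacetates into an ortho-benzyloxy group, which gives 2-aryl-2,3-dihydrobenzofuran-3-carboxylates. The oxolane closes by 1,5-insertion through the five-membered array C3–C4–C5–O1–C2, with the alkene twisted out of the carbenoid plane and remaining exocyclic. C2 is controlled by the catalyst, which distinguishes the two enantiotopic benzylic hydrogens, and C3, expected mainly cis to the C2 aryl group from the kinetic step (10), is then equilibrated by catalytic DBU through its ester- and alkene-activated proton to the more stable 2,3-trans ester 11. The step needs site selectivity over arene attack, dimerisation and reaction at the vinylogous carbon C7'; the oxygen- and aryl-activated C–H placed 1,5 to the carbenoid should secure it, and the Z alkene keeps the C7' aryl group anti to C3 so that closure onto that ring to an indene is not possible. The base treatment is ended at the epimer equilibrium, since longer exposure would draw the double bond into conjugation with the ester.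

Step 6
Reactants: 11 ethyl (2S,3S,4Z)-2-(3,4-dimethoxyphenyl)-4-(3,4-dimethoxybenzylidene)oxolane-3-carboxylate
Product: 12 [(2S,3R,4Z)-2-(3,4-dimethoxyphenyl)-4-(3,4-dimethoxybenzylidene)oxolan-3-yl]methanol
Conditions: DIBAL-H (2.5 equiv), CH2Cl2, −78 °C; aq. potassium sodium tartrate
Reagents that add atoms: none
Why: DIBAL reduction of the ester to the primary alcohol runs under non-basic conditions, so C3 should not epimerise and the alkene should stay exocyclic.

Step 7
Reactants: 12 [(2S,3R,4Z)-2-(3,4-dimethoxyphenyl)-4-(3,4-dimethoxybenzylidene)oxolan-3-yl]methanol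
Product: 13 [(2S,3R,4R)-4-(3,4-dimethoxybenzyl)-2-(3,4-dimethoxyphenyl)oxolan-3-yl]methanol
Conditions: H2 (1 atm), 10% Pd/C, EtOAc, rt, stopped after 1 equiv of H2
Reagents that add atoms: none
Why: Heterogeneous catalytic hydrogenation of the exocyclic trisubstituted styrene should deliver hydrogen to C4 from the ring face opposite the adjacent C3 hydroxymethyl group, setting C4 as R with the benzyl arm cis to the C3 arm, as is usual for 4-benzylidene-3-(hydroxymethyl)-2-aryloxolanes.

Step 8
Reactants: 13 [(2S,3R,4R)-4-(3,4-dimethoxybenzyl)-2-(3,4-dimethoxyphenyl)oxolan-3-yl]methanol; 14 angelic acid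
Product: 15 leoligin
Conditions: PPh3, DIAD, THF, 0 °C to rt
Reagents that add atoms: none
Why: Mitsunobu esterification activates the primary alcohol and not the acid, so no acyl-activated angeloyl species forms, the Z alkene should not isomerise to the tiglate, and no stereocentre is touched.

**Compound list**

1 | 4-iodo-1,2-dimethoxybenzene | COc1ccc(I)cc1OC | starting material
2 | prop-2-yn-1-ol | C#CCO | starting material
3 | 3-(3,4-dimethoxyphenyl)prop-2-yn-1-ol | COc1ccc(C#CCO)cc1OC | intermediate
4 | (2E)-3-(3,4-dimethoxyphenyl)-2-(tributylstannyl)prop-2-en-1-ol | CCCC[Sn](CCCC)(CCCC)/C(CO)=C/c1ccc(OC)c(OC)c1 | intermediate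
5 | (2E)-3-(3,4-dimethoxyphenyl)-2-iodoprop-2-en-1-ol | I/C(CO)=C/c1ccc(OC)c(OC)c1 | intermediate
6 | 3,4-dimethoxybenzyl bromide | COc1ccc(CBr)cc1OC | starting material
7 | 4-[(1E)-3-[(3,4-dimethoxybenzyl)oxy]-2-iodoprop-1-en-1-yl]-1,2-dimethoxybenzene | I/C(COCc1ccc(OC)c(OC)c1)=C/c1ccc(OC)c(OC)c1 | intermediate
8 | ethyl diazoacetate | CCOC(=O)C=[N+]=[N-] | starting material
9 | ethyl (3Z)-2-diazo-3-{[(3,4-dimethoxybenzyl)oxy]methyl}-4-(3,4-dimethoxyphenyl)but-3-enoate | CCOC(=O)C(=[N+]=[N-])/C(COCc1ccc(OC)c(OC)c1)=C/c1ccc(OC)c(OC)c1 | intermediate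
10 | ethyl (2S,3R,4Z)-2-(3,4-dimethoxyphenyl)-4-(3,4-dimethoxybenzylidene)oxolane-3-carboxylate (2,3-cis) | CCOC(=O)[C@@H]1/C(=C/c2ccc(OC)c(OC)c2)CO[C@@H]1c1ccc(OC)c(OC)c1 | intermediate
11 | ethyl (2S,3S,4Z)-2-(3,4-dimethoxyphenyl)-4-(3,4-dimethoxybenzylidene)oxolane-3-carboxylate (2,3-trans) | CCOC(=O)[C@H]1/C(=C/c2ccc(OC)c(OC)c2)CO[C@@H]1c1ccc(OC)c(OC)c1 | intermediate
12 | [(2S,3R,4Z)-2-(3,4-dimethoxyphenyl)-4-(3,4-dimethoxybenzylidene)oxolan-3-yl]methanol | OC[C@H]1/C(=C/c2ccc(OC)c(OC)c2)CO[C@@H]1c1ccc(OC)c(OC)c1 | intermediate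
13 | [(2S,3R,4R)-4-(3,4-dimethoxybenzyl)-2-(3,4-dimethoxyphenyl)oxolan-3-yl]methanol | OC[C@H]1[C@@H](Cc2ccc(OC)c(OC)c2)CO[C@@H]1c1ccc(OC)c(OC)c1 | intermediate
14 | angelic acid, (2Z)-2-methylbut-2-enoic acid | C/C=C(/C)C(=O)O | starting material
15 | leoligin, [(2S,3R,4R)-4-(3,4-dimethoxybenzyl)-2-(3,4-dimethoxyphenyl)oxolan-3-yl]methyl (2Z)-2-methylbut-2-enoate | C/C=C(/C)C(=O)OC[C@H]1[C@@H](Cc2ccc(OC)c(OC)c2)CO[C@@H]1c1ccc(OC)c(OC)c1 | target

**Totals**

Total steps: 8. Longest linear sequence: 8 steps (1 and 2 to 15).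

**Steps most likely to fail**

Step 5 (C–H insertion). The carbenoid may be consumed at its vinylogous carbon, by dimerisation or by cyclopropene formation instead of insertion. The catalyst may discriminate poorly between the two benzylic hydrogens. The base equilibration may also move the double bond into the ring. The fallback sets out from 3, returns at 13, and forms the ring through C3–C4 by a titanium(III) radical cyclisation. Alcohol 3 is converted with CBr4/PPh3 into 4-(3-bromoprop-1-yn-1-yl)-1,2-dimethoxybenzene F1. Commercial 3,4-dimethoxybenzaldehyde and vinylmagnesium bromide give racemic 1-(3,4-dimethoxyphenyl)prop-2-en-1-ol F2. Lipase PS with vinyl acetate acylates its R enantiomer and leaves (1S)-1-(3,4-dimethoxyphenyl)prop-2-en-1-ol F3. NaH joins F3 and F1 to the ether 4-[(1S)-1-{[3-(3,4-dimethoxyphenyl)prop-2-yn-1-yl]oxy}prop-2-en-1-yl]-1,2-dimethoxybenzene F4. mCPBA epoxidises the terminal alkene to 2-[(R)-(3,4-dimethoxyphenyl){[3-(3,4-dimethoxyphenyl)prop-2-yn-1-yl]oxy}methyl]oxirane F5; both epoxide epimers serve. Cp2TiCl (from Cp2TiCl2 and Zn, THF) opens the epoxide to the β-titanoxy radical at C3, which should close 5-exo-dig onto the alkyne trans to the C2 aryl group. After hydrogen abstraction and work-up this gives [(2S,3R,4E)-2-(3,4-dimethoxyphenyl)-4-(3,4-dimethoxybenzylidene)oxolan-3-yl]methanol F6. Hydrogenation of F6 under the conditions of step 7 gives 13.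

Step 4 (Pd coupling with ethyl diazoacetate). Oxidative addition and coupling at the α-branched vinyl iodide may be sluggish. The diazo unit may lose N2 to a palladium carbene and undergo migratory insertion. The alkenyl diazo product may electrocyclise to a pyrazole. The fallback sets out from 7 and returns at 9. Negishi coupling of 7 with the Reformatsky reagent BrZnCH2CO2Et (Pd(PPh3)4, THF) gives, with retention, ethyl (3Z)-3-{[(3,4-dimethoxybenzyl)oxy]methyl}-4-(3,4-dimethoxyphenyl)but-3-enoate F7. Diazo transfer to its doubly activated methylene (4-acetamidobenzenesulfonyl azide, DBU, MeCN, 0 °C) then gives 9.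

Step 7 (hydrogenation). Hydrogen may be delivered to both faces of C4, because the C2 aryl group lies on the face that must be used. The benzylic C2–O1 or allylic C5–O1 bond may undergo hydrogenolysis on palladium. The fallback sets out from 12 and returns at 13. TBDPSCl/imidazole gives tert-butyl{[(2S,3R,4Z)-2-(3,4-dimethoxyphenyl)-4-(3,4-dimethoxybenzylidene)oxolan-3-yl]methoxy}diphenylsilane F8. The bulky silyloxymethyl arm blocks its own face and has no hydroxyl to direct the metal. Homogeneous hydrogenation with [Ir(cod)(PCy3)(py)]PF6 (H2, CH2Cl2), which does not cleave benzylic C–O bonds, should give tert-butyl{[(2S,3R,4R)-4-(3,4-dimethoxybenzyl)-2-(3,4-dimethoxyphenyl)oxolan-3-yl]methoxy}diphenylsilane F9. TBAF in THF then releases 13.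

**Further compounds**

F1 | step 5 | 4-(3-bromoprop-1-yn-1-yl)-1,2-dimethoxybenzene | COc1ccc(C#CCBr)cc1OC
F2 | step 5 | rac-1-(3,4-dimethoxyphenyl)prop-2-en-1-ol | C=CC(O)c1ccc(OC)c(OC)c1
F3 | step 5 | (1S)-1-(3,4-dimethoxyphenyl)prop-2-en-1-ol | C=C[C@H](O)c1ccc(OC)c(OC)c1
F4 | step 5 | 4-[(1S)-1-{[3-(3,4-dimethoxyphenyl)prop-2-yn-1-yl]oxy}prop-2-en-1-yl]-1,2-dimethoxybenzene | C=C[C@H](OCC#Cc1ccc(OC)c(OC)c1)c1ccc(OC)c(OC)c1
F5 | step 5 | 2-[(R)-(3,4-dimethoxyphenyl){[3-(3,4-dimethoxyphenyl)prop-2-yn-1-yl]oxy}methyl]oxirane (both epimers at the oxirane carbon) | C1OC1[C@H](OCC#Cc2ccc(OC)c(OC)c2)c2ccc(OC)c(OC)c2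
F6 | step 5 | [(2S,3R,4E)-2-(3,4-dimethoxyphenyl)-4-(3,4-dimethoxybenzylidene)oxolan-3-yl]methanol | OC[C@H]1/C(=C\c2ccc(OC)c(OC)c2)CO[C@@H]1c1ccc(OC)c(OC)c1
F7 | step 4 | ethyl (3Z)-3-{[(3,4-dimethoxybenzyl)oxy]methyl}-4-(3,4-dimethoxyphenyl)but-3-enoate | CCOC(=O)C/C(COCc1ccc(OC)c(OC)c1)=C/c1ccc(OC)c(OC)c1
F8 | step 7 | tert-butyl{[(2S,3R,4Z)-2-(3,4-dimethoxyphenyl)-4-(3,4-dimethoxybenzylidene)oxolan-3-yl]methoxy}diphenylsilane | CC(C)(C)[Si](OC[C@H]1/C(=C/c2ccc(OC)c(OC)c2)CO[C@@H]1c1ccc(OC)c(OC)c1)(c1ccccc1)c1ccccc1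
F9 | step 7 | tert-butyl{[(2S,3R,4R)-4-(3,4-dimethoxybenzyl)-2-(3,4-dimethoxyphenyl)oxolan-3-yl]methoxy}diphenylsilane | CC(C)(C)[Si](OC[C@H]1[C@@H](Cc2ccc(OC)c(OC)c2)CO[C@@H]1c1ccc(OC)c(OC)c1)(c1ccccc1)c1ccccc1
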